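**Retrosynthetic overview**
1. The biaryl bond is not made by aryl–aryl coupling. The 4-aryl-3-methyl-1-naphthol ring (ring B) is built last, by an amine-catalysed atroposelective arene-forming aldol condensation of a γ-keto aldehyde that already carries naphthalene A as an aryl ketone. This ring closure creates the axis.
2. The keto aldehyde comes from a 1,2-diacylbenzene: the aryllithium of naphthalene A adds to a 3-(butenyl)phthalide (from O-benzylvanillic amide by directed ortho-metalation and pent-4-enal), followed by alcohol oxidation and alkene cleavage.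
3. Naphthalene A comes from 3,5-dimethylphenol by ortho-toluate anion/Weinreb amide annulation, O-differentiation and bromination.
4. Ring order: oxygenated ring of naphthalene A (step 4), temporary lactone (step 9), carbocyclic ring of naphthalene B with the axis (step 13). CHO to CH3 and debenzylation finish the synthesis.

Assumption: the SMILES has no stereocentre and cannot encode the configurationally stable biaryl axis, so the target is taken as the (aR)-atropisomer; axis descriptors are given in the names only, the catalyst enantiomer that delivers 23 is used in step 13 (the other gives the mirror image), and the sense of induction must be confirmed (ECD).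

**Step 1**
Reactants: 1 3,5-dimethylphenol
Product: 2 2-hydroxy-4,6-dimethylbenzaldehyde
Conditions: MgCl2, Et3N, (CH2O)n, MeCN, reflux
Reagents that add atoms: paraformaldehyde (as formaldehyde), C=O
Why: Magnesium-phenoxide-directed ortho-formylation (Casnati–Skattebøl); both ortho positions are equivalent and a second formaldehyde oxidises the benzylic alkoxide, so one aldehyde results.

**Step 2**
Reactants: 2 2-hydroxy-4,6-dimethylbenzaldehyde
Product: 3 2-(benzyloxy)-4,6-dimethylbenzaldehyde
Conditions: BnBr, K2CO3, DMF, 60 °C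
Reagents that add atoms: benzyl bromide, BrCc1ccccc1
Why: Williamson ether synthesis on the only phenol.

**Step 3**
Reactants: 3 2-(benzyloxy)-4,6-dimethylbenzaldehyde
Product: 4 methyl 2-(benzyloxy)-4,6-dimethylbenzoate
Conditions: I2, KOH, MeOH, 0 °C to rt
Reagents that add atoms: methanol, CO
Why: Oxidative esterification, in which the methyl hemiacetal is oxidised by hypoiodite; the benzyl ether and methyl groups are inert.

**Step 4**
Reactants: 4 methyl 2-(benzyloxy)-4,6-dimethylbenzoate; 5 N-methoxy-N-methylacetamide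
Product: 7 8-(benzyloxy)-6-methylnaphthalene-1,3-diol, via aryl acetone 6 (not isolated)
Conditions: LiN(iPr)2 (3 equiv), THF, −78 °C; then 5, −78 °C to rt; aq HCl
Reagents that add atoms: none
Why: Ester-directed lateral lithiation of the ortho-methyl group, acylation by the Weinreb amide, then intramolecular Claisen (Dieckmann-type) condensation of the methyl ketone enolate onto the ester and tautomerisation to the naphthalene-1,3-diol.

**Step 5**
Reactants: 7 8-(benzyloxy)-6-methylnaphthalene-1,3-diol
Product: 8 3,8-bis(benzyloxy)-6-methylnaphthalen-1-ol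
Conditions: BnBr (1.05 equiv), K2CO3, acetone, rt
Reagents that add atoms: benzyl bromide, BrCc1ccccc1
Why: Williamson etherification selective for the 3-OH, because the 1-OH is hydrogen-bonded to and shielded by the peri benzyloxy group.

**Step 6**
Reactants: 8 3,8-bis(benzyloxy)-6-methylnaphthalen-1-ol
Product: 9 1,6-bis(benzyloxy)-8-methoxy-3-methylnaphthalene
Conditions: MeI, K2CO3, DMF, 40 °C
Reagents that add atoms: iodomethane, CI
Why: Williamson O-methylation of the one remaining (peri) naphthol.

**Step 7**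
Reactants: 9 1,6-bis(benzyloxy)-8-methoxy-3-methylnaphthalene
Product: 10 2,5-bis(benzyloxy)-1-bromo-4-methoxy-7-methylnaphthalene
Conditions: NBS, MeCN, 0 °C
Reagents that add atoms: N-bromosuccinimide, O=C1CCC(=O)N1Br
Why: Electrophilic aromatic bromination at the alpha position that is ortho to the benzyloxy and para to the methoxy group, the most activated site.

**Step 8**
Reactants: 11 4-(benzyloxy)-3-methoxybenzoic acid
Product: 13 4-(benzyloxy)-N,N-diethyl-3-methoxybenzamide, via acid chloride 12 (not isolated)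
Conditions: (COCl)2, cat. DMF, CH2Cl2, 0 °C to rt; then Et2NH, aq NaOH, CH2Cl2, 0 °C
Reagents that add atoms: diethylamine, CCNCC; oxalyl chloride, O=C(Cl)C(Cl)=O (chlorine of 12 only)
Why: Acid chloride formation followed by Schotten–Baumann amidation installs the directing group.

**Step 9**
Reactants: 13 4-(benzyloxy)-N,N-diethyl-3-methoxybenzamide; 14 pent-4-enal
Product: 16 rac-5-(benzyloxy)-3-(but-3-en-1-yl)-4-methoxy-2-benzofuran-1(3H)-one, via hydroxy amide 15 (not isolated)
Conditions: s-BuLi, TMEDA, THF, −78 °C; then 14, −78 °C to rt; then aq HCl, THF, 50 °C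
Reagents that add atoms: none
Why: Directed ortho-metalation at the site between amide and methoxy (cooperative, faster than attack on the benzyl ether at −78 °C), 1,2-addition to the aldehyde and acid-promoted lactonisation; the new stereocentre is racemic and is destroyed in step 11.

**Step 10**
Reactants: 10 2,5-bis(benzyloxy)-1-bromo-4-methoxy-7-methylnaphthalene; 16 rac-5-(benzyloxy)-3-(but-3-en-1-yl)-4-methoxy-2-benzofuran-1(3H)-one
Product: 18 rac-[4-(benzyloxy)-2-(1-hydroxypent-4-en-1-yl)-3-methoxyphenyl][2,5-bis(benzyloxy)-4-methoxy-7-methylnaphthalen-1-yl]methanone (open form of its cyclic lactol), via aryllithium 17 (not isolated)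
Conditions: 10, n-BuLi, THF, −78 °C; then 16, −78 to −20 °C; H2O
Reagents that add atoms: n-butyllithium, [Li]CCCC (lithium of 17 only)
Why: Bromine–lithium exchange, then 1,2-addition of the aryllithium to the lactone carbonyl; the lithium hemiketal and the bulk of the aryl group prevent a second addition.

**Step 11**
Reactants: 18 rac-[4-(benzyloxy)-2-(1-hydroxypent-4-en-1-yl)-3-methoxyphenyl][2,5-bis(benzyloxy)-4-methoxy-7-methylnaphthalen-1-yl]methanone
Product: 19 1-{3-(benzyloxy)-6-[2,5-bis(benzyloxy)-4-methoxy-7-methyl-1-naphthoyl]-2-methoxyphenyl}pent-4-en-1-one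
Conditions: Dess–Martin periodinane, pyridine, CH2Cl2, 0 °C to rt
Reagents that add atoms: none
Why: Dess–Martin oxidation of the secondary benzylic alcohol through the open hydroxy-ketone tautomer; the pyridine buffer suppresses dehydration to an isobenzofuran.

**Step 12**
Reactants: 19 1-{3-(benzyloxy)-6-[2,5-bis(benzyloxy)-4-methoxy-7-methyl-1-naphthoyl]-2-methoxyphenyl}pent-4-en-1-one
Product: 21 4-{3-(benzyloxy)-6-[2,5-bis(benzyloxy)-4-methoxy-7-methyl-1-naphthoyl]-2-methoxyphenyl}-4-oxobutanal, via diol 20 (not isolated)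
Conditions: OsO4 (2 mol %), NaIO4, 2,6-lutidine, dioxane/H2O, rt; used at once
Reagents that add atoms: osmium tetroxide, O=[Os](=O)(=O)=O, reoxidised by sodium periodate, [Na+].[O-][I](=O)(=O)=O (source of the diol and aldehyde oxygen)
Why: Lemieux–Johnson oxidation, in which the only alkene is dihydroxylated and the glycol is cleaved by periodate; this avoids ozone, which would attack the electron-rich naphthalene.

**Step 13 (key step)**
Reactants: 21 4-{3-(benzyloxy)-6-[2,5-bis(benzyloxy)-4-methoxy-7-methyl-1-naphthoyl]-2-methoxyphenyl}-4-oxobutanal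
Product: 23 (aS)-1-[2,5-bis(benzyloxy)-4-methoxy-7-methylnaphthalen-1-yl]-6-(benzyloxy)-4-hydroxy-5-methoxynaphthalene-2-carbaldehyde, via keto tautomer 22 (not isolated)
Conditions: 5-(pyrrolidin-2-yl)-1H-tetrazole (10 mol %) of the enantiomeric series that gives 23, CHCl3, rt
Reagents that add atoms: none
Why: Proposed new method: the catalyst forms the enamine of the aldehyde, whose alpha-carbon adds in a six-membered intramolecular aldol to one face of the tetrazole-activated diaryl ketone (no other ring size is accessible), dehydration of the tertiary carbinol turns the new stereocentre into the axis (central-to-axial transfer), and enolisation of the C4 ketone aromatises irreversibly to the 1-naphthol; the closest known reaction type is the secondary-amine-catalysed atroposelective arene-forming aldol condensation of 2-aroylaryl-substituted enolisable aldehydes to 1-arylnaphthalene-2-carbaldehydes.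

**Step 14**
Reactants: 23 (aS)-1-[2,5-bis(benzyloxy)-4-methoxy-7-methylnaphthalen-1-yl]-6-(benzyloxy)-4-hydroxy-5-methoxynaphthalene-2-carbaldehyde
Product: 24 (aS)-7-(benzyloxy)-4-[2,5-bis(benzyloxy)-4-methoxy-7-methylnaphthalen-1-yl]-3-(hydroxymethyl)-8-methoxynaphthalen-1-ol
Conditions: NaBH4, THF/MeOH, 0 °C
Reagents that add atoms: none
Why: Chemoselective hydride reduction of the aldehyde; the tetra-ortho-substituted axis is not affected.

**Step 15**
Reactants: 24 (aS)-7-(benzyloxy)-4-[2,5-bis(benzyloxy)-4-methoxy-7-methylnaphthalen-1-yl]-3-(hydroxymethyl)-8-methoxynaphthalen-1-ol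
Product: 25 (aR)-4-(2,5-dihydroxy-4-methoxy-7-methylnaphthalen-1-yl)-8-methoxy-3-methylnaphthalene-1,7-diol (CNP0147277.0)
Conditions: H2 (1–4 atm), 10% Pd/C, EtOAc/MeOH, AcOH, rt, under argon on work-up
Reagents that add atoms: none
Why: Heterogeneous hydrogenolysis cleaves the three O-benzyl ethers and the naphthylmethyl C–O bond (CH2OH to CH3); the geometry of the axis is unchanged, and the descriptor changes from aS to aR only because CH3 ranks below the ring-fusion carbon.

**Compound list**
1 | 3,5-dimethylphenol | Cc1cc(C)cc(O)c1 | starting material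
2 | 2-hydroxy-4,6-dimethylbenzaldehyde | Cc1cc(C)c(C=O)c(O)c1 | intermediate
3 | 2-(benzyloxy)-4,6-dimethylbenzaldehyde | Cc1cc(C)c(C=O)c(OCc2ccccc2)c1 | intermediate
4 | methyl 2-(benzyloxy)-4,6-dimethylbenzoate | COC(=O)c1c(C)cc(C)cc1OCc1ccccc1 | intermediate
5 | N-methoxy-N-methylacetamide | CON(C)C(C)=O | starting material
6 | methyl 2-(benzyloxy)-4-methyl-6-(2-oxopropyl)benzoate | COC(=O)c1c(CC(C)=O)cc(C)cc1OCc1ccccc1 | intermediate
7 | 8-(benzyloxy)-6-methylnaphthalene-1,3-diol | Oc1cc(O)cc2cc(C)cc(OCc3ccccc3)c12 | intermediate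
8 | 3,8-bis(benzyloxy)-6-methylnaphthalen-1-ol | Oc1cc(OCc2ccccc2)cc2cc(C)cc(OCc3ccccc3)c12 | intermediate
9 | 1,6-bis(benzyloxy)-8-methoxy-3-methylnaphthalene | COc1cc(OCc2ccccc2)cc2cc(C)cc(OCc3ccccc3)c12 | intermediate
10 | 2,5-bis(benzyloxy)-1-bromo-4-methoxy-7-methylnaphthalene | COc1cc(OCc2ccccc2)c(Br)c2cc(C)cc(OCc3ccccc3)c12 | intermediate
11 | 4-(benzyloxy)-3-methoxybenzoic acid | COc1cc(C(O)=O)ccc1OCc1ccccc1 | starting material
12 | 4-(benzyloxy)-3-methoxybenzoyl chloride | COc1cc(C(Cl)=O)ccc1OCc1ccccc1 | intermediate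
13 | 4-(benzyloxy)-N,N-diethyl-3-methoxybenzamide | CCN(CC)C(=O)c1ccc(OCc2ccccc2)c(OC)c1 | intermediate
14 | pent-4-enal | C=CCCC=O | starting material
15 | rac-4-(benzyloxy)-N,N-diethyl-2-(1-hydroxypent-4-en-1-yl)-3-methoxybenzamide | CCN(CC)C(=O)c1ccc(OCc2ccccc2)c(OC)c1C(O)CCC=C | intermediate
16 | rac-5-(benzyloxy)-3-(but-3-en-1-yl)-4-methoxy-2-benzofuran-1(3H)-one | C=CCCC1OC(=O)c2ccc(OCc3ccccc3)c(OC)c12 | intermediate
17 | [2,5-bis(benzyloxy)-4-methoxy-7-methylnaphthalen-1-yl]lithium | [Li]c1c(OCc2ccccc2)cc(OC)c2c(OCc3ccccc3)cc(C)cc12 | intermediate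
18 | rac-[4-(benzyloxy)-2-(1-hydroxypent-4-en-1-yl)-3-methoxyphenyl][2,5-bis(benzyloxy)-4-methoxy-7-methylnaphthalen-1-yl]methanone | COc1cc(OCc2ccccc2)c(C(=O)c2ccc(OCc3ccccc3)c(OC)c2C(O)CCC=C)c2cc(C)cc(OCc3ccccc3)c12 | intermediate
19 | 1-{3-(benzyloxy)-6-[2,5-bis(benzyloxy)-4-methoxy-7-methyl-1-naphthoyl]-2-methoxyphenyl}pent-4-en-1-one | COc1cc(OCc2ccccc2)c(C(=O)c2ccc(OCc3ccccc3)c(OC)c2C(=O)CCC=C)c2cc(C)cc(OCc3ccccc3)c12 | intermediate
20 | rac-1-{3-(benzyloxy)-6-[2,5-bis(benzyloxy)-4-methoxy-7-methyl-1-naphthoyl]-2-methoxyphenyl}-4,5-dihydroxypentan-1-one | COc1cc(OCc2ccccc2)c(C(=O)c2ccc(OCc3ccccc3)c(OC)c2C(=O)CCC(O)CO)c2cc(C)cc(OCc3ccccc3)c12 | intermediate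
21 | 4-{3-(benzyloxy)-6-[2,5-bis(benzyloxy)-4-methoxy-7-methyl-1-naphthoyl]-2-methoxyphenyl}-4-oxobutanal | COc1cc(OCc2ccccc2)c(C(=O)c2ccc(OCc3ccccc3)c(OC)c2C(=O)CCC=O)c2cc(C)cc(OCc3ccccc3)c12 | intermediate
22 | (aS)-1-[2,5-bis(benzyloxy)-4-methoxy-7-methylnaphthalen-1-yl]-6-(benzyloxy)-5-methoxy-4-oxo-3,4-dihydronaphthalene-2-carbaldehyde | COc1cc(OCc2ccccc2)c(C2=C(C=O)CC(=O)c3c(OC)c(OCc4ccccc4)ccc23)c2cc(C)cc(OCc3ccccc3)c12 | intermediate
23 | (aS)-1-[2,5-bis(benzyloxy)-4-methoxy-7-methylnaphthalen-1-yl]-6-(benzyloxy)-4-hydroxy-5-methoxynaphthalene-2-carbaldehyde | COc1cc(OCc2ccccc2)c(-c2c(C=O)cc(O)c3c(OC)c(OCc4ccccc4)ccc23)c2cc(C)cc(OCc3ccccc3)c12 | intermediate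
24 | (aS)-7-(benzyloxy)-4-[2,5-bis(benzyloxy)-4-methoxy-7-methylnaphthalen-1-yl]-3-(hydroxymethyl)-8-methoxynaphthalen-1-ol | COc1cc(OCc2ccccc2)c(-c2c(CO)cc(O)c3c(OC)c(OCc4ccccc4)ccc23)c2cc(C)cc(OCc3ccccc3)c12 | intermediate
25 | (aR)-4-(2,5-dihydroxy-4-methoxy-7-methylnaphthalen-1-yl)-8-methoxy-3-methylnaphthalene-1,7-diol | COc1cc(O)c(-c2c(C)cc(O)c3c(OC)c(O)ccc23)c2cc(C)cc(O)c12 | target

**Totals and risks**
Total step count: 15. Longest linear sequence: 13 (steps 1–7, then 10–15).

Most likely to fail, first: step 13. The γ-keto aldehyde is a new substrate class for the arene-forming aldol, and the diaryl ketone is hindered and electron-rich, so both rate and enantioselectivity are uncertain. Fallback: starting from 21, the ring is closed without stereocontrol by an achiral amine (pyrrolidine, AcOH, toluene, 60 °C) to give the racemic aldehyde F1. Its free naphthol is then acylated with (R)-1-phenylethyl isocyanate (Et3N, DMAP, CH2Cl2), and the two diastereomeric carbamates are separated on silica gel or by crystallisation. The (aS)-carbamate F2 is cleaved with K2CO3 in MeOH and returns enantiopure 23, where the route continues with step 14.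

Second: step 10. The di-ortho-substituted aryllithium may deprotonate the lactone at its benzylic C–H instead of adding to the carbonyl. Fallback: starting from 16, reduction with (i-Bu)2AlH (CH2Cl2, −78 °C) gives the lactol F3. With 2.2 equiv of aryllithium 17 (made from 10 as before), F3 opens to the far more electrophilic hydroxy aldehyde and gives the diol F4. Double Dess–Martin oxidation of F4 gives the diketone 19, so the route is rejoined at 19 and step 11 is not needed.

Third: step 15. Hydrogenolysis of the hindered naphthylmethyl alcohol may stall after debenzylation, or may need conditions that begin to reduce the naphthalene rings. Fallback: starting from 24, ionic deoxygenation (Et3SiH, CF3CO2H, CH2Cl2, 0 °C; ionisation to the alkoxy-stabilised naphthylmethyl cation and hydride capture) gives the methyl compound F5. Its three benzyl ethers are then removed by ordinary hydrogenolysis (H2, 10% Pd/C, EtOAc/MeOH) to reach 25.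

**Further compounds**
F1 | step 13 | rac-1-[2,5-bis(benzyloxy)-4-methoxy-7-methylnaphthalen-1-yl]-6-(benzyloxy)-4-hydroxy-5-methoxynaphthalene-2-carbaldehyde (racemate of 23) | COc1cc(OCc2ccccc2)c(-c2c(C=O)cc(O)c3c(OC)c(OCc4ccccc4)ccc23)c2cc(C)cc(OCc3ccccc3)c12
F2 | step 13 | (aS)-7-(benzyloxy)-4-[2,5-bis(benzyloxy)-4-methoxy-7-methylnaphthalen-1-yl]-3-formyl-8-methoxynaphthalen-1-yl N-[(1R)-1-phenylethyl]carbamate | COc1cc(OCc2ccccc2)c(-c2c(C=O)cc(OC(=O)N[C@H](C)c3ccccc3)c3c(OC)c(OCc4ccccc4)ccc23)c2cc(C)cc(OCc3ccccc3)c12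
F3 | step 10 | rac-5-(benzyloxy)-3-(but-3-en-1-yl)-4-methoxy-1,3-dihydro-2-benzofuran-1-ol (diastereomer mixture) | C=CCCC1OC(O)c2ccc(OCc3ccccc3)c(OC)c12
F4 | step 10 | rac-1-{3-(benzyloxy)-6-[[2,5-bis(benzyloxy)-4-methoxy-7-methylnaphthalen-1-yl](hydroxy)methyl]-2-methoxyphenyl}pent-4-en-1-ol (diastereomer mixture) | COc1cc(OCc2ccccc2)c(C(O)c2ccc(OCc3ccccc3)c(OC)c2C(O)CCC=C)c2cc(C)cc(OCc3ccccc3)c12
F5 | step 15 | (aR)-7-(benzyloxy)-4-[2,5-bis(benzyloxy)-4-methoxy-7-methylnaphthalen-1-yl]-8-methoxy-3-methylnaphthalen-1-ol | COc1cc(OCc2ccccc2)c(-c2c(C)cc(O)c3c(OC)c(OCc4ccccc4)ccc23)c2cc(C)cc(OCc3ccccc3)c12
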